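Target comes up after a lag in Thursday's and Wednesday's runs, so the useful question is how far along such a curve a flask has got.

| setting | Thursday's | Wednesday's | zeta | theta |
|---|---|---|---|---|
| substrate | 1.1 M | 2.5 M | 1.7 M | 1.7 M |
| temperature | 15 °C | 26 °C |  |  |
| remark | run made earlier | run made earlier | at 10 °C until 1.5 h, from then on at 30 °C | at 10 °C throughout |
| time |  |  | 3.0 h | 3.0 h |

| Thursday's: time / h | Thursday's: target / % | Wednesday's: time / min | Wednesday's: target / % |
|---|---|---|---|
| 0.250 | 0 | 20.0 | 5.0 |
| 0.500 | 1.1 | 40.0 | 17.7 |
| 1.00 | 3.4 | 50.0 | 25.3 |
| 2.00 | 13.9 | 80.0 | 44.5 |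
| 4.00 | 37.5 | 120 | 62.3 |

(scatter of a reading: 0.5 percentage points)

- percentages count the substrate that a species holds: one idle adduct counts as two
- target is meant together with its crystals and idle adduct
- solid, in amounts per volume of the solution: crystals
- the numbers in the tables scatter with a standard deviation of 0.5 percentage points
- reactions considered so far: substrate -> intermediate A; intermediate A -> intermediate B; substrate <-> intermediate C; intermediate C -> intermediate D; intermediate B -> target; intermediate D <-> intermediate B; crystals <-> target; substrate + target <-> idle adduct; target -> over-reaction product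
- in an amount of target, one idle adduct counts as one target

- the flask that ends with the higher amount of target, in percent of the substrate charged, or "neither" when 2 percentage points or less lies between them (zeta / theta / neither)
- final target, as a percentage of the substrate charged, in zeta
- final target, as a percentage of the substrate charged, in theta

Thursday's 37.5% at 4.00 h is passed on Wednesday's curve, by interpolation, at 69.1 min. Wednesday's clock therefore reads as a stretch s = 3.48, a reading that lumps the temperature step with the change of substrate. With an equal factor per degree, the clock at 10 °C runs at c = 0.568 times the pace of the clock at 15 °C, and the clock at 30 °C at w = 5.47 times that pace.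

Zeta collects 9.05 h of Thursday-equivalent time H, the hours at 15 °C that carry a flask equally far, and theta collects 1.70 h. Theta's H lies between Thursday's readings at 1.00 h and 2.00 h, which gives me about 10.8%.

Turn the question round: for zeta not to win, it must end no more than 2 percentage points above that. Yet Wednesday stood at 62.3% by H = 6.95 h, which is less than zeta's H. If zeta stood where Wednesday stood at that H, its target would have to fall by 50 points of the charge in the last 2.10 h of H, while Wednesday's target was still rising at its last reading. I commit to the order and to theta's figure; zeta lies beyond the readings.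

The forecast says zeta, with 70% in zeta and 9.5% in theta, zeta being shaded “for possible over-reaction”. Its theta figure is lower than my 10.8%.

The simulation gives 56.2% in zeta and 10.3% in theta, so zeta ends higher.

    substrate → intermediate A (k = 3.90 × 10⁻⁵ /s, Ea = 87.0 kJ/mol)
    intermediate A → intermediate B (k = 2.60 × 10⁻⁴ /s, Ea = 87.0 kJ/mol)
    substrate ⇌ intermediate C (K = 0.150, k = 3.00 × 10⁻⁵ /s, Ea = 88.0 kJ/mol, ΔH = −6.00 kJ/mol)
    intermediate C → intermediate D (k = 1.10 × 10⁻⁴ /s, Ea = 97.0 kJ/mol)
    intermediate B → target (k = 1.70 × 10⁻⁴ /s, Ea = 78.0 kJ/mol)
    intermediate D ⇌ intermediate B (K = 8.30, k = 1.70 × 10⁻⁴ /s, Ea = 80.0 kJ/mol, ΔH = −76.0 kJ/mol)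
    crystals ⇌ target, rate k7*(cs7 - [target]) while solid is left; crystals form when [target] > cs7 (solubility = 0.0640 M, k = 0.0290 /s)
    substrate + target ⇌ idle adduct, settled at all times (K = 1.10 /M, ΔH = −64.0 kJ/mol)
    target → over-reaction product (k = 8.30 × 10⁻⁵ /s, Ea = 97.0 kJ/mol)
    (constants at 10 °C)

Zeta, at H = 9.05 h, ends below Wednesday's 62.3% and holds 27.7% over-reaction product, against 1.33% in theta. The step from target to over-reaction product has an activation energy of 97.0 kJ/mol, higher than the 78.0 kJ/mol of intermediate B to target, so the two steps do not share one stretch. For the same zeta flask read at 2.0 h, H = 3.58 h, and Thursday's readings give 32.6%. The computed flask holds 26.2% target and 9.27% over-reaction product.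

The earlier runs and the new flask come from a simulation with constants of no real substance, and the scatter is random.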